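**Retrosynthetic overview**
1. The quinone is taken back to its hydroquinone, which is oxidised in the last step. The furan ring is bought; the six-membered carbocycle is the only ring built and is formed last.
2. The hydroquinone ring is cut at C-4–C-5 and at C-2=C-3 (quinone numbering, C-2 carries the furan). This gives glyoxal (C-3/C-4) and a furan-2-ylmethyl vinyl ketone (C-2, C-1, C-6, C-5). Forward: a carbene-catalysed Stetter addition, then aldol condensation and enolisation to the arene in the same flask.
3. Enabling feature: the ring carbonyl carbons C-1 and C-4 are 1,4-related through C-5/C-6, two acyl carbons of like polarity that a Stetter umpolung can join. Ring carbon C-2 lies between furan C-2 and the C-1 carbonyl, so in the open chain it is a doubly activated CH2 that closes the ring onto the glyoxal-derived aldehyde carbon C-3.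
4. The vinyl ketone comes from a Weinreb amide, made by palladium-catalysed coupling of a zinc amide enolate with the 5-bromofuran.
5. The side chain comes from Brown allylboration of 5-bromofuran-3-carbaldehyde (sets the (S)-carbinol), cross-metathesis with 2-methylbut-2-ene and Steglich esterification.

Key step: step 6

Assumption: 5-bromofuran-3-carbaldehyde and the pentane solution of (−)-B-allyldiisopinocampheylborane are taken as catalogue items, and the single stereocentre of the target is read as (S).

**Step 1**
Reactants: 1 5-bromofuran-3-carbaldehyde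
Product: 3 (1S)-1-(5-bromofuran-3-yl)but-3-en-1-ol, via borinate ester 2 (not isolated)
Conditions: (−)-Ipc2B(allyl) (1 M in pentane, 1.2 equiv), Et2O, −78 °C; then 3 M NaOH, 30% H2O2, 0 °C to rt
Reagents that add atoms: (−)-B-allyldiisopinocampheylborane, C=CCB([C@@H]1C[C@@H]2C[C@H]([C@H]1C)C2(C)C)[C@@H]1C[C@@H]2C[C@H]([C@H]1C)C2(C)C
Why: Brown allylboration through a closed chair transition state, in which the isopinocampheyl groups derived from (+)-α-pinene steer the allyl group to the Si face of the heteroaryl aldehyde, should set the (S)-carbinol with high enantiomeric excess.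

**Step 2**
Reactants: 3 (1S)-1-(5-bromofuran-3-yl)but-3-en-1-ol
Product: 4 (1S)-1-(5-bromofuran-3-yl)-4-methylpent-3-en-1-ol
Conditions: 2-methylbut-2-ene (excess), second-generation Grubbs catalyst (H2IMes)(PCy3)Cl2Ru=CHPh (5 mol %), CH2Cl2, 40 °C
Reagents that add atoms: 2-methylbut-2-ene, CC=C(C)C
Why: Olefin cross-metathesis with excess 2-methylbut-2-ene should turn the terminal vinyl group into the trisubstituted prenyl terminus without touching the carbinol centre or the bromofuran.

**Step 3**
Reactants: 4 (1S)-1-(5-bromofuran-3-yl)-4-methylpent-3-en-1-ol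
Product: 5 (1S)-1-(5-bromofuran-3-yl)-4-methylpent-3-en-1-yl 3-methylbut-2-enoate
Conditions: 3-methylbut-2-enoic acid, DCC, DMAP (10 mol %), CH2Cl2, 0 °C to rt
Reagents that add atoms: 3-methylbut-2-enoic acid, CC(C)=CC(=O)O
Why: Steglich esterification acylates the secondary alcohol at oxygen, so the C–O bond of the stereocentre is not broken and the configuration is retained.

**Step 4**
Reactants: 5 (1S)-1-(5-bromofuran-3-yl)-4-methylpent-3-en-1-yl 3-methylbut-2-enoate
Product: 6 (1S)-1-{5-[2-(methoxy(methyl)amino)-2-oxoethyl]furan-3-yl}-4-methylpent-3-en-1-yl 3-methylbut-2-enoate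
Conditions: BrZnCH2C(O)N(OMe)Me (from BrCH2C(O)N(OMe)Me and activated Zn dust, THF, rt; 1.5 equiv), Pd(dba)2 (3 mol %), P(t-Bu)3 (3 mol %), THF, rt to 50 °C
Reagents that add atoms: 2-bromo-N-methoxy-N-methylacetamide, CON(C)C(=O)CBr
Why: Palladium-catalysed α-arylation of a Reformatsky-type zinc amide enolate (Negishi-type coupling) proceeds by oxidative addition of zerovalent palladium into the α-bromofuran C–Br bond, transmetalation and reductive elimination, and the neutral zinc enolate should leave the ester untouched.

**Step 5**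
Reactants: 6 (1S)-1-{5-[2-(methoxy(methyl)amino)-2-oxoethyl]furan-3-yl}-4-methylpent-3-en-1-yl 3-methylbut-2-enoate
Product: 8 (1S)-4-methyl-1-[5-(2-oxobut-3-en-1-yl)furan-3-yl]pent-3-en-1-yl 3-methylbut-2-enoate, via magnesium hemiaminal chelate 7 (not isolated)
Conditions: CH2=CHMgBr (1.5 equiv), THF, −78 to −40 °C; inverse quench into cold 1 M HCl/Et2O
Reagents that add atoms: vinylmagnesium bromide, C=C[Mg]Br
Why: Weinreb ketone synthesis, in which the Grignard reagent adds once to give a stable five-membered magnesium chelate that collapses to the vinyl ketone only on acidic quench, while the hindered conjugated senecioate should react much more slowly at low temperature.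

**Step 6**
Reactants: 8 (1S)-4-methyl-1-[5-(2-oxobut-3-en-1-yl)furan-3-yl]pent-3-en-1-yl 3-methylbut-2-enoate; 9 1,4-dioxane-2,3-diol
Product: 13 (1S)-1-[5-(2,5-dihydroxyphenyl)furan-3-yl]-4-methylpent-3-en-1-yl 3-methylbut-2-enoate, via glyoxal 10 (not isolated), via keto aldehyde 11 (not isolated), via cyclohexenedione 12 (not isolated)
Conditions: 9 (2 equiv), 3-benzyl-5-(2-hydroxyethyl)-4-methylthiazolium chloride (20 mol %), Et3N (50 mol %), degassed THF, 60 °C, Ar, slow addition of 8
Reagents that add atoms: none
Why: Proposed new method: the thiazol-2-ylidene adds to glyoxal 10 (set free from 9 and still masked as a hemiacetal at its second formyl group), the resulting Breslow intermediate adds 1,4 to the vinyl ketone of 8 (Stetter reaction, new C-4–C-5 bond in quinone numbering) and releases the catalyst to give the 1,4-diketone aldehyde 11, whose CH2 between furan C-2 and the ketone enolises under Et3N, adds to the unmasked aldehyde and loses water (aldol condensation, new C-2=C-3 bond) to give enedione 12, which enolises twice to the arene 13. The closest known reactions are thiazolium-catalysed Stetter additions of α-oxo aldehydes (glyoxylates, glyoxamides) and of aliphatic aldehydes to vinyl ketones, and carbene-catalysed domino Stetter–aldol–dehydration benzannulations of aromatic 1,2-dialdehydes with enones; not shown so far is glyoxal as a two-carbon unit that acts first as acyl anion and then as electrophile. The carbocycle closes in the aldol step in a 6-(enolendo)-exo-trig mode, favoured over the 5-(enolendo)-exo-trig attack of the same enolate on the C-4 ketone. No stereocentre is formed and the (S)-centre is remote from every reacting site. The step needs one Stetter addition per glyoxal and reaction at the vinyl ketone only: the intramolecular aldol of the uniquely acidic CH2 onto the highly electrophilic keto aldehyde should outrun a second intermolecular Stetter addition, the β,β-disubstituted senecioate is a poor acceptor, and hemiacetal masking should slow internal-redox isomerisation of the glyoxal adduct. Air is excluded because a quinone would oxidise the Breslow intermediate, and aromatisation makes the sequence irreversible.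

**Step 7**
Reactants: 13 (1S)-1-[5-(2,5-dihydroxyphenyl)furan-3-yl]-4-methylpent-3-en-1-yl 3-methylbut-2-enoate
Product: 14 (1S)-1-[5-(3,6-dioxocyclohexa-1,4-dien-1-yl)furan-3-yl]-4-methylpent-3-en-1-yl 3-methylbut-2-enoate (CNP0314322.1)
Conditions: Ag2O (3 equiv), Na2SO4, Et2O, rt, dark
Reagents that add atoms: none
Why: Two-electron oxidation of the hydroquinone to the para-quinone with Ag2O under neutral conditions should leave the furan, both trisubstituted alkenes, the ester and the stereocentre untouched.

**Compound list**
1 | 5-bromofuran-3-carbaldehyde | O=Cc1coc(Br)c1 | starting material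
2 | [(1S)-1-(5-bromofuran-3-yl)but-3-en-1-yl] diisopinocampheylborinate (formed in the flask) | C=CC[C@H](OB([C@@H]1C[C@@H]2C[C@H]([C@H]1C)C2(C)C)[C@@H]1C[C@@H]2C[C@H]([C@H]1C)C2(C)C)c1coc(Br)c1 | intermediate
3 | (1S)-1-(5-bromofuran-3-yl)but-3-en-1-ol | C=CC[C@H](O)c1coc(Br)c1 | intermediate
4 | (1S)-1-(5-bromofuran-3-yl)-4-methylpent-3-en-1-ol | CC(C)=CC[C@H](O)c1coc(Br)c1 | intermediate
5 | (1S)-1-(5-bromofuran-3-yl)-4-methylpent-3-en-1-yl 3-methylbut-2-enoate | CC(C)=CC[C@H](OC(=O)C=C(C)C)c1coc(Br)c1 | intermediate
6 | (1S)-1-{5-[2-(methoxy(methyl)amino)-2-oxoethyl]furan-3-yl}-4-methylpent-3-en-1-yl 3-methylbut-2-enoate | CC(C)=CC[C@H](OC(=O)C=C(C)C)c1coc(CC(=O)N(C)OC)c1 | intermediate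
7 | bromomagnesium alkoxide of the tetrahedral vinyl adduct of 6 (chelate, formed in the flask, both epimers at the new carbon) | CC(C)=CC[C@H](OC(=O)C=C(C)C)c1coc(CC(O[Mg]Br)(C=C)N(C)OC)c1 | intermediate
8 | (1S)-4-methyl-1-[5-(2-oxobut-3-en-1-yl)furan-3-yl]pent-3-en-1-yl 3-methylbut-2-enoate | CC(C)=CC[C@H](OC(=O)C=C(C)C)c1coc(CC(=O)C=C)c1 | intermediate
9 | 1,4-dioxane-2,3-diol (glyoxal ethylene glycol bis-hemiacetal) | OC1OCCOC1O | starting material
10 | glyoxal (formed in the flask) | O=CC=O | intermediate
11 | (1S)-4-methyl-1-[5-(2,5,6-trioxohexyl)furan-3-yl]pent-3-en-1-yl 3-methylbut-2-enoate (formed in the flask) | CC(C)=CC[C@H](OC(=O)C=C(C)C)c1coc(CC(=O)CCC(=O)C=O)c1 | intermediate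
12 | (1S)-1-[5-(3,6-dioxocyclohex-1-en-1-yl)furan-3-yl]-4-methylpent-3-en-1-yl 3-methylbut-2-enoate (formed in the flask) | CC(C)=CC[C@H](OC(=O)C=C(C)C)c1coc(C2=CC(=O)CCC2=O)c1 | intermediate
13 | (1S)-1-[5-(2,5-dihydroxyphenyl)furan-3-yl]-4-methylpent-3-en-1-yl 3-methylbut-2-enoate | CC(C)=CC[C@H](OC(=O)C=C(C)C)c1coc(-c2cc(O)ccc2O)c1 | intermediate
14 | (1S)-1-[5-(3,6-dioxocyclohexa-1,4-dien-1-yl)furan-3-yl]-4-methylpent-3-en-1-yl 3-methylbut-2-enoate (CNP0314322.1) | CC(C)=CC[C@H](OC(=O)C=C(C)C)c1coc(C2=CC(=O)C=CC2=O)c1 | target

**Step count and risks**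
Total step count: 7. Longest linear sequence: 7 steps (from 1).

Steps most likely to fail:

1. Step 6 (bears the label "Proposed new method:"). The carbene adduct of glyoxal may isomerise by internal redox or oligomerise faster than it adds to the enone. The keto aldehyde may take up a second enone before it cyclises. The enone may oligomerise through its acidic CH2. Fallback, a cross-coupling in place of the annulation, all known chemistry: it sets out from bromide 5 and comes back to the route at hydroquinone 13. Commercial 2-bromobenzene-1,4-diol is silylated (TBSCl, imidazole, DMF) to 2-bromo-1,4-bis(tert-butyldimethylsilyloxy)benzene F1. Bromine–lithium exchange (n-BuLi, THF, −78 °C) and trapping with 2-isopropoxy-4,4,5,5-tetramethyl-1,3,2-dioxaborolane should give 2-[2,5-bis(tert-butyldimethylsilyloxy)phenyl]-4,4,5,5-tetramethyl-1,3,2-dioxaborolane F2. Suzuki–Miyaura coupling of F2 with 5 (Pd(OAc)2, SPhos, K3PO4, toluene/H2O, 60 °C) should give the bis-silyl ether (1S)-1-{5-[2,5-bis(tert-butyldimethylsilyloxy)phenyl]furan-3-yl}-4-methylpent-3-en-1-yl 3-methylbut-2-enoate F3. HF·pyridine in THF at 0 °C should remove both silyl groups and give 13, which enters step 7.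

2. Step 5. The Grignard reagent may add to the senecioate in competition with the amide, the amide may be enolised at its activated CH2 and not attacked, and the liberated amine may add back to the vinyl ketone or the vinyl ketone may polymerise during work-up. Fallback, aldehyde addition and oxidation in place of amide acylation: it sets out from amide 6 and comes back at vinyl ketone 8. Cp2Zr(H)Cl in THF at rt should reduce the amide chemoselectively to the aldehyde (1S)-4-methyl-1-[5-(2-oxoethyl)furan-3-yl]pent-3-en-1-yl 3-methylbut-2-enoate F4. Vinylmagnesium bromide at −78 °C should add to the aldehyde far faster than to the ester and give the allylic alcohol (1S)-1-[5-(2-hydroxybut-3-en-1-yl)furan-3-yl]-4-methylpent-3-en-1-yl 3-methylbut-2-enoate F5 as both epimers. Dess–Martin periodinane (NaHCO3, CH2Cl2, 0 °C) should then give 8.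

3. Step 4. Transmetalation of the zinc amide enolate may be slow or the enolate may decompose, the bromofuran may be reduced by protodebromination, and the activated CH2 of the product may be arylated a second time. Fallback, the coupling partners with reversed polarity: it sets out from bromide 5 and comes back at amide 6. Miyaura borylation (B2pin2, Pd(dppf)Cl2, KOAc, dioxane, 80 °C) should give the boronate (1S)-4-methyl-1-[5-(4,4,5,5-tetramethyl-1,3,2-dioxaborolan-2-yl)furan-3-yl]pent-3-en-1-yl 3-methylbut-2-enoate F6. Suzuki–Miyaura coupling of F6 with 2-bromo-N-methoxy-N-methylacetamide as the sp3 electrophile (Pd(OAc)2, P(o-tol)3, K3PO4, THF/H2O, rt) should give 6.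

**Further compounds**
F1 | step 6 | 2-bromo-1,4-bis(tert-butyldimethylsilyloxy)benzene | CC(C)(C)[Si](C)(C)Oc1ccc(O[Si](C)(C)C(C)(C)C)c(Br)c1
F2 | step 6 | 2-[2,5-bis(tert-butyldimethylsilyloxy)phenyl]-4,4,5,5-tetramethyl-1,3,2-dioxaborolane | CC(C)(C)[Si](C)(C)Oc1ccc(O[Si](C)(C)C(C)(C)C)c(B2OC(C)(C)C(C)(C)O2)c1
F3 | step 6 | (1S)-1-{5-[2,5-bis(tert-butyldimethylsilyloxy)phenyl]furan-3-yl}-4-methylpent-3-en-1-yl 3-methylbut-2-enoate | CC(C)=CC[C@H](OC(=O)C=C(C)C)c1coc(-c2cc(O[Si](C)(C)C(C)(C)C)ccc2O[Si](C)(C)C(C)(C)C)c1
F4 | step 5 | (1S)-4-methyl-1-[5-(2-oxoethyl)furan-3-yl]pent-3-en-1-yl 3-methylbut-2-enoate | CC(C)=CC[C@H](OC(=O)C=C(C)C)c1coc(CC=O)c1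
F5 | step 5 | (1S)-1-[5-(2-hydroxybut-3-en-1-yl)furan-3-yl]-4-methylpent-3-en-1-yl 3-methylbut-2-enoate (both epimers at the new carbinol) | CC(C)=CC[C@H](OC(=O)C=C(C)C)c1coc(CC(O)C=C)c1
F6 | step 4 | (1S)-4-methyl-1-[5-(4,4,5,5-tetramethyl-1,3,2-dioxaborolan-2-yl)furan-3-yl]pent-3-en-1-yl 3-methylbut-2-enoate | CC(C)=CC[C@H](OC(=O)C=C(C)C)c1coc(B2OC(C)(C)C(C)(C)O2)c1
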